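**Retrosynthetic overview**

- The target is reached by one final hydrogenation of a penta-benzyl ether whose C5 side chain is still an enone; this removes the five benzyl groups and saturates the C=C.
- The dihydrofuran ring (O1–C2–C3–C3a–C7a) is the only ring formed; all benzene rings are bought. It is cut at C7a–O1 and C3a–C3, giving a para-substituted iodoarene (a 4-iodochalcone) and an enantiopure trans-chalcone epoxide that already carries O1, C2 and C3. Both bonds are made in one palladium/norbornene ortho-C–H alkylation/ipso C–O coupling.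
- Enabling feature: C3 is alpha to the aroyl C=O. In the epoxide this carbon is SN2-activated, and in the product its hydrogen is acidic, so either C3 epimer funnels to 2,3-trans while C2 keeps the C–O bond it had in the epoxide. Ring A carries O1 (at C7a) and C3 (at C3a) on neighbouring carbons and its only other substituent at C5, para to O1, so the iodoarene has two equivalent ortho C–H bonds.
- Both partners come from 2',4'-bis(benzyloxy)acetophenone by Claisen–Schmidt condensations (with 4-iodobenzaldehyde and with 4-(benzyloxy)benzaldehyde); a Juliá–Colonna epoxidation of the second enone sets C2.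

Key step: step 5

Remark on the chemistry: the SMILES is read as the (2S,3S), 2,3-trans isomer (numbering of 2,3-dihydro-1-benzofuran: O1, C2, C3, C3a, C4–C7, C7a). 2,3-trans is assumed to be the thermodynamically preferred arrangement of a 2-aryl-3-aroyl-2,3-dihydrobenzofuran.

**Route**

Step 1
Reactants: 1 2',4'-dihydroxyacetophenone
Product: 2 1-[2,4-bis(benzyloxy)phenyl]ethan-1-one
Conditions: BnBr (2.5 equiv), K2CO3 (3 equiv), DMF, 80 °C
Reagents that add atoms: benzyl bromide, BrCc1ccccc1
Why: Williamson ether synthesis in which both phenoxides are O-benzylated, the hydrogen-bonded 2-OH needing DMF and heat, and no stereocentre is formed.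

Step 2
Reactants: 2 1-[2,4-bis(benzyloxy)phenyl]ethan-1-one; 3 4-iodobenzaldehyde
Product: 4 (E)-1-[2,4-bis(benzyloxy)phenyl]-3-(4-iodophenyl)prop-2-en-1-one
Conditions: KOH (aq.), EtOH/THF, rt
Reagents that add atoms: none
Why: Claisen–Schmidt (crossed aldol) condensation of the methyl ketone enolate with a non-enolisable aldehyde followed by E1cB dehydration should give only the conjugated E-enone, the aryl iodide being inert to aqueous hydroxide at room temperature.

Step 3
Reactants: 2 1-[2,4-bis(benzyloxy)phenyl]ethan-1-one; 5 4-(benzyloxy)benzaldehyde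
Product: 6 (E)-1-[2,4-bis(benzyloxy)phenyl]-3-[4-(benzyloxy)phenyl]prop-2-en-1-one
Conditions: KOH (aq.), EtOH/THF, rt
Reagents that add atoms: none
Why: Claisen–Schmidt condensation as in step 2, which should again deliver the E-enone as the thermodynamic dehydration product.

Step 4
Reactants: 6 (E)-1-[2,4-bis(benzyloxy)phenyl]-3-[4-(benzyloxy)phenyl]prop-2-en-1-one
Product: 7 [2,4-bis(benzyloxy)phenyl]{(2S,3R)-3-[4-(benzyloxy)phenyl]oxiran-2-yl}methanone
Conditions: poly-D-leucine, urea–H2O2 (1.2 equiv), DBU (1.5 equiv), THF, rt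
Reagents that add atoms: urea–hydrogen peroxide, NC(N)=O.OO
Why: Juliá–Colonna epoxidation (Weitz–Scheffer hydroperoxide conjugate addition and ring closure inside the helical polypeptide), in which the E geometry is translated into the trans-epoxide and the D-configured polyleucine, mirror image of the L-polymer that delivers (2R,3S)-chalcone oxides, should set the (2S,3R) configuration, whose C3 becomes C2 of the target.

Step 5
Reactants: 4 (E)-1-[2,4-bis(benzyloxy)phenyl]-3-(4-iodophenyl)prop-2-en-1-one; 7 [2,4-bis(benzyloxy)phenyl]{(2S,3R)-3-[4-(benzyloxy)phenyl]oxiran-2-yl}methanone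
Product: 9 (E)-1-[2,4-bis(benzyloxy)phenyl]-3-[(2S,3S)-3-[2,4-bis(benzyloxy)benzoyl]-2-[4-(benzyloxy)phenyl]-2,3-dihydro-1-benzofuran-5-yl]prop-2-en-1-one, via cis-(2S,3R) epimer 8 (not isolated)
Conditions: 4 (1.5 equiv), 7 (1 equiv, added slowly), Pd(OAc)2 (10 mol%), XPhos (20 mol%), 1-methylbicyclo[2.2.1]hept-2-ene (1 equiv), Cs2CO3 (2.5 equiv), 1,4-dioxane, 100 °C; then DBU (0.2 equiv), rt
Reagents that add atoms: none
Why: Proposed new method: a palladium/norbornene (Catellani-type) annulation in which 4 adds oxidatively to zerovalent palladium, norbornene insertion and ortho C–H palladation give the divalent aryl–norbornyl palladacycle, and this should open 7 by SN2-type oxidative addition at the oxirane carbon next to the C=O (its C–O sigma-star is lowered by the carbonyl, the activation that makes alpha-halo ketones fast SN2 substrates), after which C(sp2)–C(sp3) reductive elimination from tetravalent palladium forms C3a–C3 and norbornene extrusion followed by C–O reductive elimination of the tethered alkoxide forms C7a–O1. The closest known reaction type is the palladium/norbornene annulation of aryl iodides with terminal epoxides to 2,3-dihydrobenzofurans, and secondary alkyl iodides are known to add to such palladacycles with inversion; new is the use of a 2,3-disubstituted, ketone-activated epoxide. The dihydrofuran ring closes by reductive elimination from a six-membered oxapalladacycle (Pd, C7a, C3a, C3, C2, O1), overall a formal [3+2] annulation of the O–C–C unit onto two neighbouring arene carbons. C2 is controlled by the epoxide, since its C–O bond is never broken ((3R) in 7 becomes (2S) in 9 only through a change of CIP priorities), whereas C3 should first form cis (epimer 8, inversion then stereoretentive reductive elimination) and, being alpha to the aroyl group, should equilibrate under Cs2CO3/DBU to the more stable 2,3-trans (3S) arrangement, so that either C3 epimer converges on 9. The step needs opening at the alpha-keto carbon and not at the benzylic one (secured by the carbonyl activation and a basic medium free of strong Lewis acids), one ortho-alkylation and not two (secured by the bridgehead-substituted norbornene; the two ortho C–H bonds of the para-substituted iodide are equivalent, so no regiochemical question arises), and C–O reductive elimination faster than retro-aldol cleavage of the alkoxide (helped by the electron-poor, enone-bearing aryl group and the bulky biarylphosphine).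

Step 6
Reactants: 9 (E)-1-[2,4-bis(benzyloxy)phenyl]-3-[(2S,3S)-3-[2,4-bis(benzyloxy)benzoyl]-2-[4-(benzyloxy)phenyl]-2,3-dihydro-1-benzofuran-5-yl]prop-2-en-1-one
Product: 10 1-(2,4-dihydroxyphenyl)-3-[(2S,3S)-3-(2,4-dihydroxybenzoyl)-2-(4-hydroxyphenyl)-2,3-dihydro-1-benzofuran-5-yl]propan-1-one
Conditions: H2 (1 atm), Pd/C (10%), THF/MeOH, rt
Reagents that add atoms: none
Why: Heterogeneous catalytic hydrogenation in which hydrogenolysis of the five aryl benzyl ethers and saturation of the conjugated C=C should occur together under neutral conditions that touch neither the chelated aryl ketones nor the stereocentres at C2 and C3.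

**Compound list**

1 | 2',4'-dihydroxyacetophenone | CC(=O)c1ccc(O)cc1O | starting material
2 | 1-[2,4-bis(benzyloxy)phenyl]ethan-1-one | CC(=O)c1ccc(OCc2ccccc2)cc1OCc1ccccc1 | intermediate
3 | 4-iodobenzaldehyde | O=Cc1ccc(I)cc1 | starting material
4 | (E)-1-[2,4-bis(benzyloxy)phenyl]-3-(4-iodophenyl)prop-2-en-1-one | O=C(/C=C/c1ccc(I)cc1)c1ccc(OCc2ccccc2)cc1OCc1ccccc1 | intermediate
5 | 4-(benzyloxy)benzaldehyde | O=Cc1ccc(OCc2ccccc2)cc1 | starting material
6 | (E)-1-[2,4-bis(benzyloxy)phenyl]-3-[4-(benzyloxy)phenyl]prop-2-en-1-one | O=C(/C=C/c1ccc(OCc2ccccc2)cc1)c1ccc(OCc2ccccc2)cc1OCc1ccccc1 | intermediate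
7 | [2,4-bis(benzyloxy)phenyl]{(2S,3R)-3-[4-(benzyloxy)phenyl]oxiran-2-yl}methanone | O=C(c1ccc(OCc2ccccc2)cc1OCc1ccccc1)[C@H]1O[C@@H]1c1ccc(OCc2ccccc2)cc1 | intermediate
8 | (E)-1-[2,4-bis(benzyloxy)phenyl]-3-[(2S,3R)-3-[2,4-bis(benzyloxy)benzoyl]-2-[4-(benzyloxy)phenyl]-2,3-dihydro-1-benzofuran-5-yl]prop-2-en-1-one (cis epimer of 9) | O=C(/C=C/c1ccc2c(c1)[C@@H](C(=O)c3ccc(OCc4ccccc4)cc3OCc3ccccc3)[C@@H](c3ccc(OCc4ccccc4)cc3)O2)c1ccc(OCc2ccccc2)cc1OCc1ccccc1 | intermediate (not isolated)
9 | (E)-1-[2,4-bis(benzyloxy)phenyl]-3-[(2S,3S)-3-[2,4-bis(benzyloxy)benzoyl]-2-[4-(benzyloxy)phenyl]-2,3-dihydro-1-benzofuran-5-yl]prop-2-en-1-one | O=C(/C=C/c1ccc2c(c1)[C@H](C(=O)c3ccc(OCc4ccccc4)cc3OCc3ccccc3)[C@@H](c3ccc(OCc4ccccc4)cc3)O2)c1ccc(OCc2ccccc2)cc1OCc1ccccc1 | intermediate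
10 | 1-(2,4-dihydroxyphenyl)-3-[(2S,3S)-3-(2,4-dihydroxybenzoyl)-2-(4-hydroxyphenyl)-2,3-dihydro-1-benzofuran-5-yl]propan-1-one | O=C(CCc1ccc2c(c1)[C@H](C(=O)c1ccc(O)cc1O)[C@@H](c1ccc(O)cc1)O2)c1ccc(O)cc1O | target

**Step count and risks**

Total step count: 6. Longest linear sequence: 5 (steps 1, 3, 4, 5, 6).

Steps most likely to fail:

1. Step 5 (Proposed new method).
 - What may go wrong: oxidative addition of the palladacycle to the hindered trans-disubstituted epoxide may be too slow. Then isomerisation of the epoxy ketone to a 1,3-diketone by zerovalent palladium, opening at the benzylic carbon, a second ortho-alkylation, or retro-aldol cleavage of the palladium alkoxide could take over. Base-induced ring opening at C3 could also erode the configuration at C2.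
 - Fallback (known chemistry; sets out from 2, comes back at 10): Claisen–Schmidt condensation of 2 with 4-hydroxybenzaldehyde (KOH, EtOH, 50 °C) should give (E)-1-[2,4-bis(benzyloxy)phenyl]-3-(4-hydroxyphenyl)prop-2-en-1-one F1. Oxidative beta-5 radical dimerisation of F1 with Ag2O (benzene/acetone, rt, dark), the reaction type that converts 4-hydroxycinnamates into trans-dihydrobenzofuran neolignans, should give racemic (E)-1-[2,4-bis(benzyloxy)phenyl]-3-[(2S*,3S*)-3-[2,4-bis(benzyloxy)benzoyl]-2-(4-hydroxyphenyl)-2,3-dihydro-1-benzofuran-5-yl]prop-2-en-1-one F2. Preparative HPLC on a chiral stationary phase should give its (2S,3S) enantiomer, (E)-1-[2,4-bis(benzyloxy)phenyl]-3-[(2S,3S)-3-[2,4-bis(benzyloxy)benzoyl]-2-(4-hydroxyphenyl)-2,3-dihydro-1-benzofuran-5-yl]prop-2-en-1-one F3. Hydrogenation of F3 under the conditions of step 6 should give 10.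

2. Step 6.
 - What may go wrong: over-reduction, namely hydrogenolysis of the benzylic C2–O1 bond (ring opening) once the para-hydroxyl group is free, or stalling at the hindered ortho-benzyl ethers.
 - Fallback (sets out from 9, comes back at 10): chemoselective conjugate reduction of the enone with [(Ph3P)CuH]6 (benzene, rt) should give 1-[2,4-bis(benzyloxy)phenyl]-3-[(2S,3S)-3-[2,4-bis(benzyloxy)benzoyl]-2-[4-(benzyloxy)phenyl]-2,3-dihydro-1-benzofuran-5-yl]propan-1-one F4. Non-reductive, Lewis-acid debenzylation of F4 with BCl3 and pentamethylbenzene as cation scavenger (CH2Cl2, −78 °C) should give 10.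

3. Step 4.
 - What may go wrong: slow conversion and eroded enantioselectivity with the electron-rich, ortho-alkoxy-substituted enone, and acid-triggered ring opening or Meinwald rearrangement of the para-alkoxyphenyl epoxide during purification.
 - Fallback (sets out from 2, uses 5, comes back at 7): alpha-chlorination of the lithium enolate of 2 (LiHMDS, THF, −78 °C; then TsCl) should give 2-chloro-1-[2,4-bis(benzyloxy)phenyl]ethan-1-one F5. A catalytic asymmetric Darzens condensation of F5 with 5 under a cinchona-derived quaternary ammonium phase-transfer catalyst (LiOH, Bu2O, 0 °C), with the pseudoenantiomer chosen that leads to the (2S,3R) series, should give the trans-epoxy ketone 7 by C–C and C–O bond formation instead of alkene oxidation.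

**Further compounds**

F1 | step 5 | (E)-1-[2,4-bis(benzyloxy)phenyl]-3-(4-hydroxyphenyl)prop-2-en-1-one | O=C(/C=C/c1ccc(O)cc1)c1ccc(OCc2ccccc2)cc1OCc1ccccc1
F2 | step 5 | racemic (E)-1-[2,4-bis(benzyloxy)phenyl]-3-[(2S*,3S*)-3-[2,4-bis(benzyloxy)benzoyl]-2-(4-hydroxyphenyl)-2,3-dihydro-1-benzofuran-5-yl]prop-2-en-1-one (both enantiomers written) | O=C(/C=C/c1ccc2c(c1)[C@H](C(=O)c3ccc(OCc4ccccc4)cc3OCc3ccccc3)[C@@H](c3ccc(O)cc3)O2)c1ccc(OCc2ccccc2)cc1OCc1ccccc1.O=C(/C=C/c1ccc2c(c1)[C@@H](C(=O)c3ccc(OCc4ccccc4)cc3OCc3ccccc3)[C@H](c3ccc(O)cc3)O2)c1ccc(OCc2ccccc2)cc1OCc1ccccc1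
F3 | step 5 | (E)-1-[2,4-bis(benzyloxy)phenyl]-3-[(2S,3S)-3-[2,4-bis(benzyloxy)benzoyl]-2-(4-hydroxyphenyl)-2,3-dihydro-1-benzofuran-5-yl]prop-2-en-1-one | O=C(/C=C/c1ccc2c(c1)[C@H](C(=O)c3ccc(OCc4ccccc4)cc3OCc3ccccc3)[C@@H](c3ccc(O)cc3)O2)c1ccc(OCc2ccccc2)cc1OCc1ccccc1
F4 | step 6 | 1-[2,4-bis(benzyloxy)phenyl]-3-[(2S,3S)-3-[2,4-bis(benzyloxy)benzoyl]-2-[4-(benzyloxy)phenyl]-2,3-dihydro-1-benzofuran-5-yl]propan-1-one | O=C(CCc1ccc2c(c1)[C@H](C(=O)c3ccc(OCc4ccccc4)cc3OCc3ccccc3)[C@@H](c3ccc(OCc4ccccc4)cc3)O2)c1ccc(OCc2ccccc2)cc1OCc1ccccc1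
F5 | step 4 | 2-chloro-1-[2,4-bis(benzyloxy)phenyl]ethan-1-one | O=C(CCl)c1ccc(OCc2ccccc2)cc1OCc1ccccc1
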